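## The problem

The target is a sesquiterpenoid arene. A trans-fused decalin (rings A and B, drimane numbering) carries the C4 gem-dimethyl group, an angular methyl on C10 and a methyl-bearing C7=C8 alkene. It is joined through the C9–C11 methylene to a benzene ring oxygenated at C2', C3', C5' and C6', and one of the two oxygens next to the lone aromatic hydrogen (C4'–H) is a hydrogen sulfate.

Three contiguous stereocentres, C5, C9 and C10, must be set as (5S,9R,10S). H5 and the C10 methyl are trans, and C11 lies on the face opposite the C10 methyl, axial on ring B (the 9-epi arrangement of the drimane family). Any method that equilibrates C9, or delivers hydrogen to C9 from the open face, therefore gives the wrong epimer.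

C5 can be bought and can steer the quaternary C10, because a new bond on C10 enters anti to the C5 substituent. The C10 methyl can then steer C9, because a nucleophile adding to an sp2 C9 prefers the axial path anti to that methyl. The hard carbon–carbon bonds are those around the two fully substituted carbons C4 and C10.

The fragile parts are three. The aryl hydrogen sulfate is acid- and heat-labile and must come last. The hydroxyhydroquinone is oxidised by air to the hydroxyquinone. The C7=C8 alkene next to an ortho phenol closes to a chroman or migrates to C8=C9 under strong acid, so Lewis-acid ether cleavage is excluded once arene and alkene share a molecule.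

The four phenolic oxygens form two equivalent pairs, so the sulfate must be directed to a hydroxyl flanking C4'–H and stopped after one transfer.

The key step is possible because ring B, with its C7=C8(CH3) unit and the C5 stereocentre, is the skeleton of carvone. The isopropenyl carbon of carvone already carries both methyls of C4 and lacks only the bond to C3.

## Retrosynthesis

**Sulfate and arene.** The S–O bond of target 26 is cut first, which leads to tetraol 25. The tetraol is taken back through the 2,5-dihydroxyquinone 24 and the 2,5-dimethoxyquinone 23 to the tetramethoxyarene 22. Oxidative demethylation, hydroxide exchange and dithionite reduction replace an acidic four-fold ether cleavage that the alkene and ortho phenol would not survive. Compound 22 is robust and easily purified. The forward sequence must place one sulfate on a hydroxyl that flanks C4'–H.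

**C9–C11 bond.** In 22 the bond between C9 and the benzylic carbon C11 is cut, together with the C7–H bond that replaces an enol triflate (21). Cutting C11–C1' instead would need an axial C9 aldehyde that epimerises, followed by a benzylic deoxygenation. Cutting C9–C10 would reopen the quaternary centre. The chosen cut leads to silyl enol ether 19 and from there to enone 13 and benzyl chloride 17, used as its Grignard reagent 18. The forward conjugate addition must reach a β-carbon next to a quaternary centre and enter anti to the C10 methyl. In return it sets C9 and marks C7=C8 through the enolate.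

**Arene fragment.** The benzylic C–C bond of 17 is cut to alcohol 16, and 16 is cut to 1,2,4,5-tetramethoxybenzene 14. The only aromatic positions of 14 lie between two methoxy groups, so lithiation is unambiguous.

**Carbonyl transposition.** Enone 13 is the 1,3-transposed isomer of the enone that carvone supplies. It is traced through allylic alcohols 12 and 11 and epoxy ketone 10 to the 7-en-9-one 9. The three-step epoxidation, Wharton transposition and oxidation is chosen over a 1,2-addition with oxidative transposition. That alternative would put C11 on C9 before the hydrogen and would end with the wrong C9 epimer. The sulfone is removed at the stage of 11, where no reducible group competes.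

**Ring A (key disconnection).** In 9 the C3–C4 bond is cut. This opens ring A to the dialkylated carvone 8, which carries an isopropenyl group on C5 and a 2-(phenylsulfonyl)allyl group on C10. Cutting C4–C5 or C1–C10 instead would destroy a stereocentre that carvone provides or that is cheaply set. The forward step must generate a tertiary radical at C4 selectively and close a six-membered ring onto the vinyl sulfone. No stereocentre is at stake.

**Quaternary C10.** Compound 8 is cut at the two C10–C bonds to (R)-carvone 4 through 6-methylcarvone 6, with methyl first and the sulfonylallyl group second so that the larger group enters anti to the isopropenyl group. The electrophile 3 is cut to alcohol 2 and phenyl vinyl sulfone 1.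

## Roads not taken

**Alternative 1:** The cut removes C4–C5 and C9–C10 at once, leading to the open-chain (2Z,6E)-farnesylarene A2. A2 would be made from aryllithium 15 and (2Z,6E)-farnesyl bromide A1. A chiral Lewis-acid-assisted Brønsted acid (SnCl4 with a chiral binaphthol monoether) would protonate the terminal alkene and close both rings. The Z-alkene places C11 axial, and loss of H7 gives A3, which is identical with compound 22.

- Merits: this is by far the shortest way to 22, two to three steps against fourteen, and it forms all three stereocentres in one operation.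
- Weak points: the Z-alkene forces the arylmethyl group into an axial position in the chair–chair transition state, which slows the second ring closure and favours monocyclic or isomerised products. The terminating cation at C8 can lose any of three protons, giving C7=C8, C8=C9 and exocyclic alkenes, or be trapped by an ortho methoxy oxygen. The electron-rich arene competes for the acid. Enantiocontrol rests on a stoichiometric chiral promoter. A1 must be made isomerically pure.
- Comparison: the chosen plan is much longer. Against that it sets the absolute configuration from (R)-carvone, the C9 configuration by substrate control, and an alkene position defined by a regiospecific enol triflate, with no isomer separation. If step count alone decided, Alternative 1 would win.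

**Alternative 2:** The cut removes C7–C8 and C9–C10 of ring B. The 2-silyloxydiene A4 (the kinetic silyl enol ether of the ring A methyl ketone) would add the (E)-aryl propenyl ketone A5 in an endo Diels–Alder reaction to give adduct A6.

- Merits: it is convergent, brings the whole arene in with C11, and sets C9 against C10 in one step.
- Weak points: the diene terminus that becomes C10 is fully substituted and the s-cis conformer is strained against the gem-dimethyl group. The dienophile is a β-substituted enone whose aroyl group is twisted by two ortho methoxy groups. The adduct is racemic unless a chiral Lewis acid tolerates four methoxy groups. A6 carries oxygen at C6 and C11 that must be removed, lacks the C5 stereocentre (C5=C6) and lacks the C7=C8 alkene, so at least six corrective steps follow.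
- Comparison: Alternative 2 forms more of the skeleton per step than the chosen plan. The chosen plan offsets this with a secure C5/C10 relationship and no oxidation-state repair on ring B beyond one transposition.

**Alternative 3:** The cut is made in the arene (C2'–C3'). The cyclobutenone A7, made from a squaric ester, the C11 organometallic of the decalin and a 2-ethoxyvinyl nucleophile, would open thermally to a dienylketene and close to hydroquinone A8 (Moore rearrangement).

- Merits: the arene is born differentiated. A8 has free hydroxyls only at C2' and C5', and the C5' hydroxyl next to C4'–H is sterically distinct from the other. This is better than the statistical monosulfation of the chosen plan.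
- Weak points: the ethyl and methyl ethers of A8 cannot be removed after sulfation without acid, so the advantage is lost unless cleavable groups replace them. The route also presupposes a neopentyl C11 organometallic of the 9-epi-drim-7-ene, so the decalin, the quaternary C10 and the axial C9 remain unsolved.
- Comparison: the chosen plan solves the decalin and pays with a less selective last step. Against this it sets a commercial symmetric arene, recycling of unsulfated material through 24, and a differentiated fallback.

Key step: step 5

**Conventions.** Drimane numbering is used. β is the face of the C10 methyl group. C1' bears C11 and C4' bears hydrogen. Rotation about C11–C1' exchanges C2' with C6' and C3' with C5', so sulfation of either hydroxyl flanking C4'–H gives the target.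

**Assumption.** The hydrogen sulfate is drawn as the free acid. It would be handled as its pyridinium or sodium salt and brought to the acid form by cold cation exchange.

## Route

Step 1
Reactants: 1 phenyl vinyl sulfone
Product: 2 2-(phenylsulfonyl)prop-2-en-1-ol
Conditions: aq. CH2O (37%), DABCO, THF/H2O, rt
Reagents that add atoms: formaldehyde, C=O
Why: Morita–Baylis–Hillman hydroxymethylation; the amine adds to the vinyl sulfone, the α-sulfonyl carbanion takes up formaldehyde and loss of the amine restores the alkene, as known for aryl vinyl sulfones and aldehydes.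

Step 2
Reactants: 2 2-(phenylsulfonyl)prop-2-en-1-ol
Product: 3 3-bromo-2-(phenylsulfonyl)prop-1-ene
Conditions: PBr3, Et2O, 0 °C
Reagents that add atoms: phosphorus tribromide, BrP(Br)Br
Why: Standard conversion of a primary allylic alcohol into the bromide through its phosphite ester; the electron-poor alkene is inert to the reagent.

Step 3
Reactants: 4 (R)-carvone
Product: 6 (5R,6RS)-2,6-dimethyl-5-(prop-1-en-2-yl)cyclohex-2-en-1-one (6-methylcarvone; both C6 epimers), via lithium dienolate of carvone 5 (not isolated)
Conditions: LiN(i-Pr)2, THF, −78 °C; MeI, −78 → 0 °C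
Reagents that add atoms: iodomethane, CI
Why: Kinetic α'-deprotonation of the enone gives the cross-conjugated dienolate, which is C-methylated; the new centre is erased in step 4, so the epimer mixture is of no consequence.

Step 4
Reactants: 6 6-methylcarvone; 3 3-bromo-2-(phenylsulfonyl)prop-1-ene
Product: 8 (5S,6S)-2,6-dimethyl-6-[2-(phenylsulfonyl)prop-2-en-1-yl]-5-(prop-1-en-2-yl)cyclohex-2-en-1-one (methyl cis and sulfonylallyl trans to the isopropenyl group), via lithium enolate of 6-methylcarvone 7 (not isolated)
Conditions: LiN(i-Pr)2, THF, −78 °C; 3, −78 → −20 °C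
Reagents that add atoms: none
Why: Enolate alkylation by addition–elimination on the 2-sulfonylallyl bromide; the electrophile should approach the trisubstituted enolate anti to the isopropenyl group on C5, which sets the quaternary carbon (drimane C10) with the side chain trans and the methyl cis to that group.

Step 5
Reactants: 8 dialkylated carvone
Product: 9 2ξ-(phenylsulfonyl)-11-nordrim-7-en-9-one (5α-H; 10β-CH3; both C2 epimers)
Conditions: Fe(acac)3 (30 mol%), PhSiH3, EtOH/(CH2OH)2, 60 °C
Reagents that add atoms: none
Why: An iron hydride formed from Fe(acac)3 and PhSiH3 should transfer a hydrogen atom to the terminal CH2 of the electron-rich 1,1-disubstituted isopropenyl alkene, giving the tertiary C4 radical. This nucleophilic radical adds to the terminal CH2 (C3) of the electron-poor 2-sulfonylallyl group, forming C3–C4 and an α-sulfonyl radical at C2, which divalent iron reduces and ethanol protonates. The closest known reaction type is the iron-hydride hydrogen-atom-transfer reductive coupling of an unactivated alkene with an electron-poor alkene (a Giese-type addition), including ring closures of carvone-derived isopropenyl groups onto tethered acceptors. Ring A closes in a 6-endo-trig mode through a chair in which C5–C4 and C10–C1 are both equatorial on ring B; 5-exo attack at C2 would hit the substituted alkene carbon, is polarity-mismatched and would leave an unstabilised primary radical. No lasting stereocentre is formed: C4 carries two methyls, C2 arises as an epimer mixture that step 8 erases, and the trans ring fusion is already fixed by C5 (from carvone) and C10 (from step 4). The step needs hydrogen-atom transfer to the isopropenyl group and not to the enone or vinyl sulfone, which the slow reaction of metal hydrides with electron-poor alkenes secures. It also needs ring closure to outrun reduction of the tertiary radical, which the quaternary C10 in the tether and the strong acceptor favour.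

Step 6
Reactants: 9 2ξ-(phenylsulfonyl)-11-nordrim-7-en-9-one
Product: 10 7α,8α-epoxy-2ξ-(phenylsulfonyl)-11-nordriman-9-one
Conditions: 30% H2O2, NaOH, MeOH, 0 °C → rt
Reagents that add atoms: hydrogen peroxide, OO
Why: Weitz–Scheffer nucleophilic epoxidation of the enone; hydroperoxide should add to C7 along the axial path on the α face, and the sulfone and the isolated ring carbons are untouched.

Step 7
Reactants: 10 epoxy ketone
Product: 11 2ξ-(phenylsulfonyl)-11-nordrim-8-en-7α-ol
Conditions: N2H4·H2O, AcOH (cat.), MeOH, 0 °C → rt
Reagents that add atoms: none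
Why: Wharton transposition; the epoxy hydrazone fragments with loss of N2 to the C8=C9 alkene while the C7–O bond, and with it the α configuration, is retained.

Step 8
Reactants: 11 2ξ-(phenylsulfonyl)-11-nordrim-8-en-7α-ol
Product: 12 11-nordrim-8-en-7α-ol
Conditions: Na(Hg) (6% Na), Na2HPO4, MeOH/THF, −20 °C → rt
Reagents that add atoms: none
Why: Reductive desulfonylation of an unactivated alkyl phenyl sulfone by electron transfer; it is placed here because neither the allylic alcohol nor the trisubstituted alkene is reduced, and the C2 epimers converge.

Step 9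
Reactants: 12 11-nordrim-8-en-7α-ol
Product: 13 11-nordrim-8-en-7-one (5α-H; 10β-CH3)
Conditions: Dess–Martin periodinane, NaHCO3, CH2Cl2, rt
Reagents that add atoms: none
Why: Dess–Martin oxidation of a secondary allylic alcohol to the enone under buffered, non-acidic conditions; the C7 configuration no longer matters.

Step 10
Reactants: 14 1,2,4,5-tetramethoxybenzene
Product: 16 (2,3,5,6-tetramethoxyphenyl)methanol, via (2,3,5,6-tetramethoxyphenyl)lithium 15 (not isolated)
Conditions: n-BuLi, THF, 0 °C → rt; (CH2O)n, −78 °C → rt
Reagents that add atoms: formaldehyde (as paraformaldehyde), C=O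
Why: Directed ortho-lithiation at the position flanked by two methoxy groups (the only kind of aromatic C–H present), followed by addition of the aryllithium to formaldehyde.

Step 11
Reactants: 16 (2,3,5,6-tetramethoxyphenyl)methanol
Product: 17 3-(chloromethyl)-1,2,4,5-tetramethoxybenzene
Conditions: SOCl2, Et2O, 0 °C; used crude
Reagents that add atoms: thionyl chloride, O=S(Cl)Cl
Why: Chlorination of an electron-rich benzylic alcohol through its chlorosulfite; the chloride is ionisable and is therefore used without storage.

Step 12
Reactants: 17 3-(chloromethyl)-1,2,4,5-tetramethoxybenzene; 13 11-nordrim-8-en-7-one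
Product: 19 trimethylsilyl enol ether of the conjugate adduct: 11-(2,3,5,6-tetramethoxyphenyl)-7-(trimethylsilyloxy)-9-epi-drim-7-ene (5α-H; 9β-H; 10β-CH3), via (2,3,5,6-tetramethoxybenzyl)magnesium chloride 18 (not isolated)
Conditions: Mg, THF, 0 °C; then CuBr·SMe2 (cat.), Me3SiCl, HMPA, 13, −78 → −40 °C; Et3N
Reagents that add atoms: chlorotrimethylsilane, C[Si](C)(C)Cl
Why: Copper-catalysed, chlorosilane-accelerated conjugate addition of a benzylic Grignard reagent; the benzyl group should enter C9 along the axial path anti to the C10 methyl (the sense known from 1α-alkylation of steroidal 1-en-3-ones), which sets the 9S centre with C11 on the α face. The silyl enol ether records the future alkene position at C7=C8.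

Step 13
Reactants: 19 trimethylsilyl enol ether
Product: 21 enol triflate: 11-(2,3,5,6-tetramethoxyphenyl)-9-epi-drim-7-en-7-yl trifluoromethanesulfonate, via lithium C7 enolate 20 (not isolated)
Conditions: MeLi, THF, 0 °C; PhNTf2, −78 °C → rt
Reagents that add atoms: N-phenylbis(trifluoromethanesulfonimide), O=S(=O)(N(c1ccccc1)S(=O)(=O)C(F)(F)F)C(F)(F)F
Why: Cleavage of the Si–O bond by methyllithium regenerates the regiodefined lithium enolate, which is O-sulfonylated by the triflimide; no equilibration toward C6 is possible under these conditions.

Step 14
Reactants: 21 enol triflate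
Product: 22 3-[(5S,9R,10S)-drim-7-en-11-yl]-1,2,4,5-tetramethoxybenzene (9-epi-drimane: 5α-H; 9β-H; 10β-CH3)
Conditions: Pd(OAc)2, PPh3, HCO2H, Bu3N, DMF, 60 °C
Reagents that add atoms: none
Why: Palladium-catalysed formate reduction of a vinyl triflate: oxidative addition to zerovalent palladium, formate exchange, loss of CO2 and reductive elimination of the vinyl C–H bond, which leaves the alkene at C7=C8.

Step 15
Reactants: 22 tetramethoxyarene
Product: 23 3-[(5S,9R,10S)-drim-7-en-11-yl]-2,5-dimethoxy-1,4-benzoquinone
Conditions: (NH4)2Ce(NO3)6, MeCN/H2O, 0 °C
Reagents that add atoms: water, O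
Why: Oxidative demethylation of a para-dimethoxyarene by tetravalent cerium; the two para pairs of the arene are equivalent, so only one quinone can form, and the isolated trisubstituted alkene is not attacked at 0 °C.

Step 16
Reactants: 23 dimethoxyquinone
Product: 24 3-[(5S,9R,10S)-drim-7-en-11-yl]-2,5-dihydroxy-1,4-benzoquinone
Conditions: NaOH (2 M aq.), MeOH/THF, rt → 50 °C; then cold dilute HCl to pH 3
Reagents that add atoms: sodium hydroxide, [Na+].[OH-]
Why: Both methoxy groups are vinylogous esters and are exchanged by hydroxide through addition–elimination, as for simple 3-alkyl-2,5-dimethoxybenzoquinones; base is used so that the alkene never meets strong acid.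

Step 17
Reactants: 24 dihydroxyquinone
Product: 25 3-[(5S,9R,10S)-drim-7-en-11-yl]benzene-1,2,4,5-tetraol
Conditions: Na2S2O4, EtOAc/H2O, rt, argon; used at once
Reagents that add atoms: none
Why: Dithionite reduction of a quinone to the hydroquinone; the tetraol reverts to 24 in air, so it is dried and carried on under argon.

Step 18
Reactants: 25 tetraol
Product: 26 2,4,5-trihydroxy-3-{[(1R,4aS,8aS)-2,5,5,8a-tetramethyl-1,4,4a,5,6,7,8,8a-octahydronaphthalen-1-yl]methyl}phenyl hydrogen sulfate (the target)
Conditions: SO3·pyridine (1 equiv), pyridine/DMF, 0 °C, argon; cold H+ exchange resin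
Reagents that add atoms: sulfur trioxide–pyridine complex, [O-]S(=O)(=O)[n+]1ccccc1
Why: O-Sulfation of a phenol by an amine–sulfur trioxide complex; the two hydroxyls flanking C4'–H are equivalent and less hindered than those flanking the C11 side chain, so the first sulfate should go there. One equivalent of reagent limits a second transfer, and unreacted tetraol returns to 24 on exposure to air and can be recycled.

## Compound list

1 | phenyl vinyl sulfone | C=CS(=O)(=O)c1ccccc1 | starting material
2 | 2-(phenylsulfonyl)prop-2-en-1-ol | OCC(=C)S(=O)(=O)c1ccccc1 | intermediate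
3 | 3-bromo-2-(phenylsulfonyl)prop-1-ene | BrCC(=C)S(=O)(=O)c1ccccc1 | intermediate
4 | (R)-carvone | CC1=CC[C@H](CC1=O)C(C)=C | starting material
5 | lithium dienolate of carvone (C1–O–Li, C1=C6) | CC1=CC[C@@H](C(C)=C)C=C1O[Li] | intermediate (not isolated)
6 | (5R,6RS)-2,6-dimethyl-5-(prop-1-en-2-yl)cyclohex-2-en-1-one (6-methylcarvone) | CC1=CC[C@@H](C(C)=C)C(C)C1=O | intermediate
7 | lithium enolate of 6-methylcarvone | CC1=CC[C@@H](C(C)=C)C(C)=C1O[Li] | intermediate (not isolated)
8 | (5S,6S)-2,6-dimethyl-6-[2-(phenylsulfonyl)prop-2-en-1-yl]-5-(prop-1-en-2-yl)cyclohex-2-en-1-one | CC1=CC[C@@H](C(C)=C)[C@](C)(CC(=C)S(=O)(=O)c2ccccc2)C1=O | intermediate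
9 | 2ξ-(phenylsulfonyl)-11-nordrim-7-en-9-one (5α-H, 10β-CH3) | CC1=CC[C@H]2C(C)(C)CC(S(=O)(=O)c3ccccc3)C[C@]2(C)C1=O | intermediate
10 | 7α,8α-epoxy-2ξ-(phenylsulfonyl)-11-nordriman-9-one | C[C@@]12O[C@@H]1C[C@H]3C(C)(C)CC(S(=O)(=O)c4ccccc4)C[C@]3(C)C2=O | intermediate
11 | 2ξ-(phenylsulfonyl)-11-nordrim-8-en-7α-ol | CC1=C[C@@]2(C)CC(S(=O)(=O)c3ccccc3)CC(C)(C)[C@@H]2C[C@H]1O | intermediate
12 | 11-nordrim-8-en-7α-ol | CC1=C[C@@]2(C)CCCC(C)(C)[C@@H]2C[C@H]1O | intermediate
13 | 11-nordrim-8-en-7-one (5α-H, 10β-CH3) | CC1=C[C@@]2(C)CCCC(C)(C)[C@@H]2CC1=O | intermediate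
14 | 1,2,4,5-tetramethoxybenzene | COc1cc(OC)c(OC)cc1OC | starting material
15 | (2,3,5,6-tetramethoxyphenyl)lithium | [Li]c1c(OC)c(OC)cc(OC)c1OC | intermediate (not isolated)
16 | (2,3,5,6-tetramethoxyphenyl)methanol | OCc1c(OC)c(OC)cc(OC)c1OC | intermediate
17 | 3-(chloromethyl)-1,2,4,5-tetramethoxybenzene | ClCc1c(OC)c(OC)cc(OC)c1OC | intermediate
18 | (2,3,5,6-tetramethoxybenzyl)magnesium chloride | Cl[Mg]Cc1c(OC)c(OC)cc(OC)c1OC | intermediate (not isolated)
19 | 11-(2,3,5,6-tetramethoxyphenyl)-7-(trimethylsilyloxy)-9-epi-drim-7-ene (5α-H, 9β-H, 10β-CH3) | CC1=C(O[Si](C)(C)C)C[C@H]2C(C)(C)CCC[C@]2(C)[C@@H]1Cc1c(OC)c(OC)cc(OC)c1OC | intermediate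
20 | lithium C7 enolate of the conjugate adduct | CC1=C(O[Li])C[C@H]2C(C)(C)CCC[C@]2(C)[C@@H]1Cc1c(OC)c(OC)cc(OC)c1OC | intermediate (not isolated)
21 | 11-(2,3,5,6-tetramethoxyphenyl)-9-epi-drim-7-en-7-yl trifluoromethanesulfonate | CC1=C(OS(=O)(=O)C(F)(F)F)C[C@H]2C(C)(C)CCC[C@]2(C)[C@@H]1Cc1c(OC)c(OC)cc(OC)c1OC | intermediate
22 | 3-[(5S,9R,10S)-drim-7-en-11-yl]-1,2,4,5-tetramethoxybenzene | CC1=CC[C@H]2C(C)(C)CCC[C@]2(C)[C@@H]1Cc1c(OC)c(OC)cc(OC)c1OC | intermediate
23 | 3-[(5S,9R,10S)-drim-7-en-11-yl]-2,5-dimethoxy-1,4-benzoquinone | CC1=CC[C@H]2C(C)(C)CCC[C@]2(C)[C@@H]1CC1=C(OC)C(=O)C=C(OC)C1=O | intermediate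
24 | 3-[(5S,9R,10S)-drim-7-en-11-yl]-2,5-dihydroxy-1,4-benzoquinone | CC1=CC[C@H]2C(C)(C)CCC[C@]2(C)[C@@H]1CC1=C(O)C(=O)C=C(O)C1=O | intermediate
25 | 3-[(5S,9R,10S)-drim-7-en-11-yl]benzene-1,2,4,5-tetraol | CC1=CC[C@H]2C(C)(C)CCC[C@]2(C)[C@@H]1Cc1c(O)c(O)cc(O)c1O | intermediate
26 | 2,4,5-trihydroxy-3-[(5S,9R,10S)-drim-7-en-11-yl]phenyl hydrogen sulfate | CC1=CC[C@H]2C(C)(C)CCC[C@]2(C)[C@@H]1Cc1c(O)c(O)cc(OS(=O)(=O)O)c1O | target

## Step count and least certain steps

Total step count: 18. Longest linear sequence: 15 steps (1, 2, 4–9, 12–18) from phenyl vinyl sulfone, or 14 counted from (R)-carvone.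

**Step 5 (key step).** The likeliest failure is capture of the tertiary radical by a hydrogen donor before ring closure, which would merely hydrogenate the isopropenyl group. Hydrogen-atom transfer to the vinyl sulfone is a second possibility. The fallback sets out from 8 and generates the radical at a fixed site with a controllable donor concentration. HBr in acetic acid at 0 °C should add across the isopropenyl group to give the tertiary bromide 5-(2-bromopropan-2-yl)-2,6-dimethyl-6-[2-(phenylsulfonyl)prop-2-en-1-yl]cyclohex-2-en-1-one F1. Slow addition of Bu3SnH and AIBN in benzene at 80 °C should then effect the same 6-endo closure. The fallback returns to the route at 9.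

**Step 12.** Conjugate addition at C9, which is neopentyl-like and faces an α-methyl group, may be too slow. Direct 1,2-addition, enolisation of 13 or homocoupling of the benzylic reagent would then take over. The fallback makes the C9–C11 bond intramolecularly and sets out from 12.

- O-Alkylation of 12 with 17 (NaH, Bu4NI, DMF) would give the 7α-(2,3,5,6-tetramethoxybenzyl) ether of 11-nordrim-8-en-7α-ol F2.
- n-BuLi in THF at −78 °C should trigger a [2,3]-Wittig rearrangement. It is suprafacial, so the axial 7α oxygen delivers C11 to the α face of C9 while the alkene moves to C7=C8. The product is 11-(2,3,5,6-tetramethoxyphenyl)-9-epi-drim-7-en-11-ol F3.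
- Barton–McCombie deoxygenation through the S-methyl xanthate of that carbinol F4 (NaH, CS2, MeI; then Bu3SnH, AIBN, toluene, 90 °C) returns to the route at 22.

This fallback depends on the α configuration of the epoxide formed in step 6.

**Step 18.** Over-sulfation and incomplete site discrimination among four phenolic hydroxyls are likely, made worse by air oxidation during handling. The yield of monosulfate is statistically limited. The fallback sets out from 24 and leaves only two free hydroxyls of different hindrance.

- Acetylation (Ac2O, Et3N, CH2Cl2, 0 °C) would give 2,5-diacetoxy-3-[(5S,9R,10S)-drim-7-en-11-yl]-1,4-benzoquinone F5.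
- Dithionite reduction would give the 2,5-diacetoxyhydroquinone F6, whose free hydroxyls flank C4'–H and C1' respectively.
- SO3·pyridine in acetonitrile at 0 °C, with no excess base so that ortho acyl shifts stay slow, should sulfate the hydroxyl next to C4'–H to give the diacetoxy monosulfate F7.
- K2CO3 in degassed methanol at 0 °C, followed by cation exchange, removes both acetates and returns to the route at 26.

**Step 7.** Hydrazone formation at the C9 carbonyl, which lies between a quaternary carbon and the epoxide carbon, may be slow, so that opening of the epoxide by hydrazine competes. The fallback avoids condensation at C9 and sets out from 10.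

- NaBH4 in methanol at 0 °C would give 7α,8α-epoxy-2ξ-(phenylsulfonyl)-11-nordriman-9-ol F8.
- NaH, CS2 and MeI would give its S-methyl xanthate F9.
- Bu3SnH and AIBN in benzene at 80 °C should generate the C9 radical, which opens the adjacent epoxide to the C8=C9 alkene and a C7 alkoxyl radical that is reduced. This returns to the route at 11.

## Further compounds

F1 | step 5 | 5-(2-bromopropan-2-yl)-2,6-dimethyl-6-[2-(phenylsulfonyl)prop-2-en-1-yl]cyclohex-2-en-1-one (ring stereocentres as in 8) | CC1=CC[C@@H](C(C)(C)Br)[C@](C)(CC(=C)S(=O)(=O)c2ccccc2)C1=O
F2 | step 12 | 7α-(2,3,5,6-tetramethoxybenzyl) ether of 11-nordrim-8-en-7α-ol | CC1=C[C@@]2(C)CCCC(C)(C)[C@@H]2C[C@H]1OCc1c(OC)c(OC)cc(OC)c1OC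
F3 | step 12 | 11-(2,3,5,6-tetramethoxyphenyl)-9-epi-drim-7-en-11-ol (C11 epimers) | CC1=CC[C@H]2C(C)(C)CCC[C@]2(C)[C@@H]1C(O)c1c(OC)c(OC)cc(OC)c1OC
F4 | step 12 | O-[11-(2,3,5,6-tetramethoxyphenyl)-9-epi-drim-7-en-11-yl] S-methyl dithiocarbonate | CC1=CC[C@H]2C(C)(C)CCC[C@]2(C)[C@@H]1C(OC(=S)SC)c1c(OC)c(OC)cc(OC)c1OC
F5 | step 18 | 2,5-diacetoxy-3-[(5S,9R,10S)-drim-7-en-11-yl]-1,4-benzoquinone | CC1=CC[C@H]2C(C)(C)CCC[C@]2(C)[C@@H]1CC1=C(OC(C)=O)C(=O)C=C(OC(C)=O)C1=O
F6 | step 18 | 2,5-diacetoxy-3-[(5S,9R,10S)-drim-7-en-11-yl]benzene-1,4-diol | CC1=CC[C@H]2C(C)(C)CCC[C@]2(C)[C@@H]1Cc1c(OC(C)=O)c(O)cc(OC(C)=O)c1O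
F7 | step 18 | 2,5-diacetoxy-3-[(5S,9R,10S)-drim-7-en-11-yl]-4-hydroxyphenyl hydrogen sulfate (sulfate on the oxygen next to C4'–H) | CC1=CC[C@H]2C(C)(C)CCC[C@]2(C)[C@@H]1Cc1c(OC(C)=O)c(OS(=O)(=O)O)cc(OC(C)=O)c1O
F8 | step 7 | 7α,8α-epoxy-2ξ-(phenylsulfonyl)-11-nordriman-9-ol (C9 epimers) | C[C@@]12O[C@@H]1C[C@H]3C(C)(C)CC(S(=O)(=O)c4ccccc4)C[C@]3(C)C2O
F9 | step 7 | O-[7α,8α-epoxy-2ξ-(phenylsulfonyl)-11-nordriman-9-yl] S-methyl dithiocarbonate | C[C@@]12O[C@@H]1C[C@H]3C(C)(C)CC(S(=O)(=O)c4ccccc4)C[C@]3(C)C2OC(=S)SC
A1 | alternative 1 | (2Z,6E)-farnesyl bromide | BrC/C=C(C)\CC/C=C(C)/CCC=C(C)C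
A2 | alternative 1 | 3-[(2Z,6E)-farnesyl]-1,2,4,5-tetramethoxybenzene | COc1cc(OC)c(OC)c(C/C=C(C)\CC/C=C(C)/CCC=C(C)C)c1OC
A3 | alternative 1 | 3-[(5S,9R,10S)-drim-7-en-11-yl]-1,2,4,5-tetramethoxybenzene (identical with 22) | CC1=CC[C@H]2C(C)(C)CCC[C@]2(C)[C@@H]1Cc1c(OC)c(OC)cc(OC)c1OC
A4 | alternative 2 | tert-butyldimethylsilyl enol ether of 1-acetyl-2,6,6-trimethylcyclohexene (2-silyloxydiene) | C=C(O[Si](C)(C)C(C)(C)C)C1=C(C)CCCC1(C)C
A5 | alternative 2 | (E)-1-(2,3,5,6-tetramethoxyphenyl)but-2-en-1-one | C/C=C/C(=O)c1c(OC)c(OC)cc(OC)c1OC
A6 | alternative 2 | endo Diels–Alder adduct, C5=C6 silyl enol ether with C11 ketone | C[C@H]1CC(O[Si](C)(C)C(C)(C)C)=C2C(C)(C)CCC[C@]2(C)[C@@H]1C(=O)c1c(OC)c(OC)cc(OC)c1OC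
A7 | alternative 3 | 2-[(5S,9R,10S)-drim-7-en-11-yl]-4-(2-ethoxyvinyl)-4-hydroxy-3-methoxycyclobut-2-en-1-one | CC1=CC[C@H]2C(C)(C)CCC[C@]2(C)[C@@H]1CC1=C(OC)C(O)(C=COCC)C1=O
A8 | alternative 3 | 3-ethoxy-6-methoxy-2,5-dihydroxy arene carrying the drim-7-en-11-yl group | CC1=CC[C@H]2C(C)(C)CCC[C@]2(C)[C@@H]1Cc1c(O)c(OCC)cc(O)c1OC
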